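## Retrosynthetic overview

- The target is cut at the C3–O acyl bond into the trans-(2R,3S)-benzofuran-3-ol and (2Z)-2-(acetoxymethyl)but-2-enoic acid; this acylation is the last step.
- The dihydrofuran ring is the only ring made (the benzene ring is bought). It is closed at O1–C7a by intramolecular SNAr of the C2 alkoxide on an aryl fluoride para to the acetyl group, after the carbon skeleton is complete.
- The key C2–C3 bond joins 5-acetyl-2-fluoro-4-methoxybenzaldehyde to the silyl enol ether of isobutyraldehyde. The enol ether's oxygen-bearing carbon (the former aldehyde carbon, normally an acceptor) is made a donor as a γ-siloxyallylchromium species, generated by photoredox C–H activation and added under chiral chromium control. This one step sets both stereocentres (anti, 1S,2R).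
- The aldehyde comes from Rieche formylation of 1-(4-fluoro-2-methoxyphenyl)ethanone. The acid comes from methyl but-2-ynoate by syn-hydroalumination and formaldehyde trapping (fixes Z), saponification and acetylation.

Assumption: L* is the enantiomer of 2,2'-(cyclopropane-1,1-diyl)bis(3a,8a-dihydro-8H-indeno[1,2-d]oxazole) that gives the (1S,2R) adduct in step 3; both enantiomers are sold and the choice is fixed by one test run.

## Route

Step 1
Reactants: 1 2-methylpropanal (isobutyraldehyde)
Product: 2 tri(propan-2-yl)[(2-methylprop-1-en-1-yl)oxy]silane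
Conditions: iPr3SiOTf (1.1 equiv), Et3N (1.5 equiv), CH2Cl2, 0 °C → rt; distil
Reagents that add atoms: triisopropylsilyl trifluoromethanesulfonate, CC(C)[Si](OS(=O)(=O)C(F)(F)F)(C(C)C)C(C)C
Why: Soft enolisation and O-silylation of an α-branched aldehyde (silyl enol ether formation) can give only this one enol ether, no stereocentre is formed, and the bulky silyl group is chosen so that the radical cation in step 3 loses a proton and not the silyl group.

Step 2
Reactants: 3 1-(4-fluoro-2-methoxyphenyl)ethan-1-one
Product: 4 5-acetyl-2-fluoro-4-methoxybenzaldehyde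
Conditions: Cl2CHOMe (1.5 equiv), TiCl4 (3 equiv), CH2Cl2, 0 °C → rt; ice/H2O
Reagents that add atoms: dichloromethyl methyl ether, COC(Cl)Cl; water, O
Why: Rieche formylation (electrophilic aromatic substitution) goes para to OMe and ortho to F, the only activated site not flanked by two substituents and meta to the acetyl group; no stereocentre is formed.

Step 3
Reactants: 4 5-acetyl-2-fluoro-4-methoxybenzaldehyde; 2 tri(propan-2-yl)[(2-methylprop-1-en-1-yl)oxy]silane (3 equiv)
Product: 6 1-{4-fluoro-5-[(1S,2R)-1-hydroxy-3-methyl-2-{[tri(propan-2-yl)silyl]oxy}but-3-en-1-yl]-2-methoxyphenyl}ethan-1-one, via allylchromium 5 (not isolated)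
Conditions: CrCl2 (10 mol %), L* (12 mol %), 9-mesityl-10-methylacridinium perchlorate (3 mol %), 2,6-lutidine (20 mol %), CH2Cl2, 450 nm LEDs, rt
Reagents that add atoms: none
Why: Proposed new method: the excited acridinium oxidises enol ether 2 to its radical cation, lutidine removes an allylic methyl proton to give the 1-siloxy-2-methylallyl radical, divalent chromium traps it as the trivalent allylchromium 5 (chromium on CH2, bulky siloxy group trans to it), and 5 adds through its oxygen-bearing γ-carbon to the aldehyde of 4 in a closed Zimmerman–Traxler chair with aryl and siloxy both equatorial (anti), the chiral bis(oxazoline) on chromium choosing the aldehyde face so that C1 (S) and C2 (R) are set together, after which protonation of the chromium alkoxide by lutidinium releases 6 and reduction of the trivalent chromium by the acridine radical returns chromium dichloride to the cycle; the closest known reaction types are the photoredox/chromium dual-catalytic Nozaki–Hiyama–Kishi-type allylation of aldehydes with alkenes or enol ethers via radical-cation deprotonation (anti-selective, enantioselective with bis(oxazoline)–chromium) and the stoichiometric anti-selective γ-alkoxyallylchromium addition, the new elements being the 2-methyl-substituted siloxyallyl donor combined with asymmetric induction and the aryl ketone bystander, which allylchromium reagents leave alone.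

Step 4
Reactants: 6 1-{4-fluoro-5-[(1S,2R)-1-hydroxy-3-methyl-2-{[tri(propan-2-yl)silyl]oxy}but-3-en-1-yl]-2-methoxyphenyl}ethan-1-one
Product: 8 1-[(2R,3S)-3-hydroxy-6-methoxy-2-(prop-1-en-2-yl)-2,3-dihydro-1-benzofuran-5-yl]ethan-1-one, via ammonium alkoxide 7 (not isolated)
Conditions: Bu4NF (1.5 equiv), THF, 0 → 50 °C; recrystallise to upgrade ee
Reagents that add atoms: none
Why: Fluoride cleaves the Si–O bond and the freed C2 alkoxide displaces the fluoride para to the acetyl group by intramolecular SNAr (desilylative SNAr; the C1 oxygen could only close a four-membered ring), and since no bond to either stereocentre is broken the anti (1S,2R) adduct becomes the trans (2R,3S) dihydrobenzofuranol.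

Step 5
Reactants: 9 methyl but-2-ynoate
Product: 11 methyl (2Z)-2-(hydroxymethyl)but-2-enoate, via vinylalane 10 (not isolated)
Conditions: iBu2AlH (1.2 equiv), N-methylmorpholine N-oxide (1.2 equiv), THF, 0 °C; then HCHO (gas, from cracked paraformaldehyde), −20 °C → rt; aq. potassium sodium tartrate
Reagents that add atoms: formaldehyde, C=O
Why: Conjugate syn-hydroalumination of the ynoate (vinylalumination) puts H and Al cis, and formaldehyde is taken up at the α-carbon with retention (or, through the allenolate, on the side away from the β-methyl), so the ester and the β-methyl end up cis (Z) in this aldol-type addition.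

Step 6
Reactants: 11 methyl (2Z)-2-(hydroxymethyl)but-2-enoate
Product: 12 (2Z)-2-(hydroxymethyl)but-2-enoic acid (sarracinic acid)
Conditions: LiOH·H2O (3 equiv), THF/H2O 3:1, 0 °C → rt; then 1 M HCl to pH 2
Reagents that add atoms: lithium hydroxide, [Li+].[OH-]
Why: Ester saponification under mild aqueous base does not touch the trisubstituted alkene, so the Z geometry is kept.

Step 7
Reactants: 12 (2Z)-2-(hydroxymethyl)but-2-enoic acid
Product: 13 (2Z)-2-[(acetyloxy)methyl]but-2-enoic acid
Conditions: Ac2O (2.5 equiv), pyridine, CH2Cl2, 0 °C → rt; then H2O/THF, rt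
Reagents that add atoms: acetic anhydride, CC(=O)OC(C)=O
Why: O-acetylation of the primary alcohol, with any mixed anhydride at the acid hydrolysed in the aqueous stir, and with no amine more nucleophilic than pyridine present so that SN2' attack on the new allylic acetate is avoided.

Step 8
Reactants: 13 (2Z)-2-[(acetyloxy)methyl]but-2-enoic acid (1.5 equiv); 8 1-[(2R,3S)-3-hydroxy-6-methoxy-2-(prop-1-en-2-yl)-2,3-dihydro-1-benzofuran-5-yl]ethan-1-one
Product: 15 (2R,3S)-5-acetyl-6-methoxy-2-(prop-1-en-2-yl)-2,3-dihydro-1-benzofuran-3-yl (2Z)-2-[(acetyloxy)methyl]but-2-enoate (CNP0221694.1), via mixed anhydride 14 (not isolated)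
Conditions: 2,4,6-Cl3C6H2COCl (1.5 equiv), iPr2NEt (3 equiv), toluene, rt, 1 h; then 8, 80 °C; Et3N-washed SiO2
Reagents that add atoms: none
Why: Yamaguchi-type mixed-anhydride esterification without a nucleophilic catalyst: the alcohol attacks the unhindered enoyl carbonyl of 14, the C3–O bond of 8 is never broken (configuration retained), and base-only conditions avoid benzylic ionisation, SN2' loss of acetate and Z → E isomerisation.

## Compound list

1 | 2-methylpropanal (isobutyraldehyde) | CC(C)C=O | starting material
2 | tri(propan-2-yl)[(2-methylprop-1-en-1-yl)oxy]silane | CC(C)=CO[Si](C(C)C)(C(C)C)C(C)C | intermediate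
3 | 1-(4-fluoro-2-methoxyphenyl)ethan-1-one | CC(=O)c1ccc(F)cc1OC | starting material
4 | 5-acetyl-2-fluoro-4-methoxybenzaldehyde | CC(=O)c1cc(C=O)c(F)cc1OC | intermediate
5 | dichloro[(2E)-2-methyl-3-{[tri(propan-2-yl)silyl]oxy}prop-2-en-1-yl]chromium (bis(oxazoline) ligand not drawn) | C/C(C[Cr](Cl)Cl)=C\O[Si](C(C)C)(C(C)C)C(C)C | intermediate
6 | 1-{4-fluoro-5-[(1S,2R)-1-hydroxy-3-methyl-2-{[tri(propan-2-yl)silyl]oxy}but-3-en-1-yl]-2-methoxyphenyl}ethan-1-one | CC(=O)c1cc([C@H](O)[C@H](O[Si](C(C)C)(C(C)C)C(C)C)C(C)=C)c(F)cc1OC | intermediate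
7 | tetrabutylammonium (1S,2R)-1-(5-acetyl-2-fluoro-4-methoxyphenyl)-1-hydroxy-3-methylbut-3-en-2-olate | CC(=O)c1cc([C@H](O)[C@H]([O-])C(C)=C)c(F)cc1OC.CCCC[N+](CCCC)(CCCC)CCCC | intermediate
8 | 1-[(2R,3S)-3-hydroxy-6-methoxy-2-(prop-1-en-2-yl)-2,3-dihydro-1-benzofuran-5-yl]ethan-1-one | C=C(C)[C@H]1Oc2cc(OC)c(C(C)=O)cc2[C@@H]1O | intermediate
9 | methyl but-2-ynoate | CC#CC(=O)OC | starting material
10 | methyl (2E)-2-[bis(2-methylpropyl)alumanyl]but-2-enoate | COC(=O)/C(=C\C)[Al](CC(C)C)CC(C)C | intermediate
11 | methyl (2Z)-2-(hydroxymethyl)but-2-enoate | COC(=O)/C(=C\C)CO | intermediate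
12 | (2Z)-2-(hydroxymethyl)but-2-enoic acid | OC(=O)/C(=C\C)CO | intermediate
13 | (2Z)-2-[(acetyloxy)methyl]but-2-enoic acid | OC(=O)/C(=C\C)COC(C)=O | intermediate
14 | (2Z)-2-[(acetyloxy)methyl]but-2-enoic 2,4,6-trichlorobenzoic anhydride | O=C(OC(=O)/C(=C\C)COC(C)=O)c1c(Cl)cc(Cl)cc1Cl | intermediate
15 | (2R,3S)-5-acetyl-6-methoxy-2-(prop-1-en-2-yl)-2,3-dihydro-1-benzofuran-3-yl (2Z)-2-[(acetyloxy)methyl]but-2-enoate | C=C(C)[C@H]1Oc2cc(OC)c(C(C)=O)cc2[C@@H]1OC(=O)/C(=C\C)COC(C)=O | target

## Step count and risks

Total steps: 8. Longest linear sequence: 4 steps (steps 2, 3, 4 and 8 from compound 3; the acid branch, steps 5 to 8, is equally long).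

**Step 3 (highest risk).** The catalytic, enantioselective version with this 2-methyl siloxyallyl donor is untested. Possible failures are a Lewis-acid Mukaiyama-type aldol of 2 with 4, loss of the silyl group from the radical cation, or poor ee or anti selectivity. The fallback sets out from 4 and comes back at 8, and makes the same C2–C3 bond with a different nucleophilic α-oxyallyl metal. Methacrolein and benzoic anhydride (FeCl3 cat.) give 2-methylprop-2-ene-1,1-diyl dibenzoate F1. Compounds 4 and F1 are coupled by iridium-catalysed transfer hydrogenation ([Ir(cod)Cl]2, SEGPHOS of the enantiomer found to give the 1S,2R product, 4-cyano-3-nitrobenzoic acid, K3PO4, iPrOH, THF, 70 °C). Here an α-(benzoyloxy)allyliridium species adds anti-selectively to give (1S,2R)-1-(5-acetyl-2-fluoro-4-methoxyphenyl)-1-hydroxy-3-methylbut-3-en-2-yl benzoate F2. K2CO3 in MeOH (rt → 50 °C) then removes the benzoate and the alkoxide closes the ring by SNAr, giving 8.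

**Step 8.** The alcohol is a hindered, ionisable benzylic one, and the acid can isomerise to the E form or lose its allylic acetate by SN2' attack. The fallback sets out from 12 (with 8) and comes back at 15, moving the acetate to the very end. Compound 12 is silylated (TBSCl, imidazole, DMF; then K2CO3, MeOH/H2O to cleave the silyl ester) to (2Z)-2-{[(tert-butyldimethylsilyl)oxy]methyl}but-2-enoic acid F3. This acid has no allylic leaving group and so tolerates carbodiimide coupling with 8 (EDC·HCl, DMAP cat., CH2Cl2, 0 °C), giving (2R,3S)-5-acetyl-6-methoxy-2-(prop-1-en-2-yl)-2,3-dihydro-1-benzofuran-3-yl (2Z)-2-{[(tert-butyldimethylsilyl)oxy]methyl}but-2-enoate F4. Buffered desilylation (Bu4NF/AcOH, THF, 0 °C) gives (2R,3S)-5-acetyl-6-methoxy-2-(prop-1-en-2-yl)-2,3-dihydro-1-benzofuran-3-yl (2Z)-2-(hydroxymethyl)but-2-enoate F5, and Ac2O/pyridine gives 15.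

**Step 2.** The ring is deactivated by the acetyl group, and more so once TiCl4 chelates the acetyl and methoxy oxygens, so the formylation may stall. The fallback sets out from 3 and comes back at 4. NBS (MeCN, rt) brominates the same position to give 1-(5-bromo-4-fluoro-2-methoxyphenyl)ethan-1-one F6. Palladium-catalysed reductive carbonylation (Pd(OAc)2, di(1-adamantyl)-n-butylphosphine, CO/H2 1:1 at 5 bar, TMEDA, toluene, 100 °C) then turns the C–Br bond into the formyl group of 4 with the ketone untouched.

## Further compounds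

F1 | step 3 | 2-methylprop-2-ene-1,1-diyl dibenzoate | C=C(C)C(OC(=O)c1ccccc1)OC(=O)c1ccccc1
F2 | step 3 | (1S,2R)-1-(5-acetyl-2-fluoro-4-methoxyphenyl)-1-hydroxy-3-methylbut-3-en-2-yl benzoate | CC(=O)c1cc([C@H](O)[C@H](OC(=O)c2ccccc2)C(C)=C)c(F)cc1OC
F3 | step 8 | (2Z)-2-{[(tert-butyldimethylsilyl)oxy]methyl}but-2-enoic acid | OC(=O)/C(=C\C)CO[Si](C)(C)C(C)(C)C
F4 | step 8 | (2R,3S)-5-acetyl-6-methoxy-2-(prop-1-en-2-yl)-2,3-dihydro-1-benzofuran-3-yl (2Z)-2-{[(tert-butyldimethylsilyl)oxy]methyl}but-2-enoate | C=C(C)[C@H]1Oc2cc(OC)c(C(C)=O)cc2[C@@H]1OC(=O)/C(=C\C)CO[Si](C)(C)C(C)(C)C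
F5 | step 8 | (2R,3S)-5-acetyl-6-methoxy-2-(prop-1-en-2-yl)-2,3-dihydro-1-benzofuran-3-yl (2Z)-2-(hydroxymethyl)but-2-enoate | C=C(C)[C@H]1Oc2cc(OC)c(C(C)=O)cc2[C@@H]1OC(=O)/C(=C\C)CO
F6 | step 2 | 1-(5-bromo-4-fluoro-2-methoxyphenyl)ethan-1-one | CC(=O)c1cc(Br)c(F)cc1OC
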